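**Retrosynthetic overview**

1. Euchrenone a17 ⇒ acetate removal and allyl-to-prenyl cross-metathesis at C-8 of ring A; the acid-labile prenyl group is carried as an allyl group until ring D exists.
2. Ring D (the dihydropyran on ring B) ⇒ cut at both its aryl C–CH2 bond and its O–C(CH3)2 bond: a [3+3] annulation of isoprene onto the 4'-phenol of a complete (2S)-flavanone. Enabling feature: in ring B, O-4' is free and its ortho carbon C-3' (C-5' is equivalent) is unsubstituted, and the ring-D carbon bound to oxygen (C-2'') is a gem-dimethyl carbon. A C5 diene can therefore bond to C-3' as a primary allyl cation and to O-4' as a tertiary cation, while ring A is switched off by the C-4 carbonyl and a 7-acetate.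
3. Stereocentre C-2 of ring C ⇒ rhodium-catalysed asymmetric 1,4-addition of 4-hydroxyphenylboronic acid to an 8-allylchromone.
4. 8-Allyl group ⇒ aromatic Claisen rearrangement of the 7-allyl ether of 7-hydroxychromone.
5. Ring order: rings A and C are bought as the chromone, ring B is attached in step 3, and ring D is the only ring built, closed last in step 4.

Key step: step 4

Assumption: (S)-MeO-F12-BIPHEP is taken to deliver the aryl group to the face of C-2 that gives the (2S)-flavanone, by analogy with (S)-biaryl bisphosphines in additions to cyclohexenone; should the sense be the opposite, the (R)-ligand is used and nothing else changes.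

**Route**

Step 1
Reactants: 1 7-hydroxy-4H-chromen-4-one; 2 allyl bromide
Product: 3 7-(allyloxy)-4H-chromen-4-one
Conditions: K2CO3 (1.5 equiv), acetone, reflux
Reagents that add atoms: none
Why: Williamson ether synthesis, in which the acidic 7-hydroxyl (para to the pyranone carbonyl) is alkylated by the allylic bromide under a weak base that leaves the chromone ring closed.

Step 2
Reactants: 3 7-(allyloxy)-4H-chromen-4-one
Product: 5 8-allyl-4-oxo-4H-chromen-7-yl acetate, via 8-allyl-7-hydroxychromone 4 (not isolated)
Conditions: PhNEt2, 200 °C, sealed tube; then 25 °C, Ac2O, DMAP (cat.)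
Reagents that add atoms: acetic anhydride, CC(=O)OC(C)=O
Why: Aromatic Claisen rearrangement, which should go to C-8 rather than C-6 because the C-7–C-8 bond of a 7-oxygenated chromone has the higher double-bond character (as with 7-allyloxycoumarins and 7-allyloxyflavones), followed by DMAP-catalysed acetylation of the freed phenol in the same flask, which also deactivates ring A for step 4.

Step 3
Reactants: 5 8-allyl-4-oxo-4H-chromen-7-yl acetate; 6 4-hydroxyphenylboronic acid
Product: 7 (S)-8-allyl-2-(4-hydroxyphenyl)-4-oxochroman-7-yl acetate
Conditions: [Rh(OH)(cod)]2 (1.5 mol%), (S)-MeO-F12-BIPHEP (3.3 mol%), 6 (3 equiv), CH2Cl2/H2O 10:1, 25 °C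
Reagents that add atoms: none
Why: Rhodium-catalysed asymmetric 1,4-addition of an arylboronic acid to a chromone (Hayashi–Miyaura reaction, known for chromones with electron-poor biaryl bisphosphines), in which the chiral ligand on monovalent rhodium sets C-2 as S by enantioface-selective aryl insertion, and the base-free aqueous medium should keep the acetate, the allyl group and ring C intact.

Step 4
Reactants: 7 (S)-8-allyl-2-(4-hydroxyphenyl)-4-oxochroman-7-yl acetate; 8 isoprene
Product: 10 (S)-8-allyl-2-(2,2-dimethylchroman-6-yl)-4-oxochroman-7-yl acetate, via ortho-prenylphenol 9 (not isolated)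
Conditions: AgOTf (10 mol%), 8 (3 equiv), ClCH2CH2Cl, 25 °C, sealed tube, dark
Reagents that add atoms: none
Why: Silver triflate (together with the triflic acid it can release) turns isoprene into the 1,1-dimethylallyl cation, which attacks C-3' of ring B ortho to the free hydroxyl through its primary end (Friedel–Crafts alkylation) to give ortho-prenylphenol 9; Markovnikov protonation of its trisubstituted alkene then lets O-4' add to the gem-dimethyl carbon, so the aryl C–CH2 bond and the O–C(CH3)2 bond are formed in one flask. The closest known reaction type is the acid- or AgOTf-catalysed [3+3] annulation of phenols with isoprene to 2,2-dimethylchromans, established for para-substituted phenols. Ring D closes by a 6-endo-trig hydroalkoxylation at the tertiary carbon. No new stereocentre is formed, and C-2 is expected to survive because the medium is non-basic, non-nucleophilic and at room temperature. The step needs site selectivity for ring B over ring A and over the allyl group: ring B carries the only free phenol (hydroxyl-directed ortho attack, both ortho positions equivalent), ring A is deactivated by the C-4 carbonyl and the 7-acetate, and the monosubstituted allyl alkene is far harder to protonate than isoprene or a prenyl group. The six-membered chroman rather than a dihydrobenzofuran should result because carbon–carbon bonding occurs at the unhindered primary end and ring closure at the tertiary carbon.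

Step 5
Reactants: 10 (S)-8-allyl-2-(2,2-dimethylchroman-6-yl)-4-oxochroman-7-yl acetate; 11 2-methylbut-2-ene
Product: 12 (S)-2-(2,2-dimethylchroman-6-yl)-8-(3-methylbut-2-en-1-yl)-4-oxochroman-7-yl acetate
Conditions: second-generation Grubbs catalyst RuCl2(=CHPh)(PCy3)(H2IMes) (5 mol%), 11 (excess), CH2Cl2, 40 °C, sealed tube
Reagents that add atoms: none
Why: Olefin cross-metathesis of a terminal alkene with excess 2-methylbut-2-ene is the standard allyl-to-prenyl conversion, the trisubstituted product is inert to further metathesis, and the ketone, acetate, chroman and C-2 are not involved.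

Step 6
Reactants: 12 (S)-2-(2,2-dimethylchroman-6-yl)-8-(3-methylbut-2-en-1-yl)-4-oxochroman-7-yl acetate
Product: 13 euchrenone a17, (S)-2-(2,2-dimethylchroman-6-yl)-7-hydroxy-8-(3-methylbut-2-en-1-yl)chroman-4-one
Conditions: NH4OAc (excess), MeOH/H2O 4:1, 25 °C
Reagents that add atoms: none
Why: Ammonium acetate-mediated hydrolysis of an activated aryl acetate (ester cleavage at neutral pH) should free O-7 without a base strong enough to open ring C by retro-oxa-Michael reaction and without acid that would cyclise the prenyl group onto O-7, so the S centre is kept.

**Compound list**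

1 | 7-hydroxy-4H-chromen-4-one | O=c1ccoc2cc(O)ccc12 | starting material
2 | allyl bromide | C=CCBr | starting material
3 | 7-(allyloxy)-4H-chromen-4-one | O=c1ccoc2cc(OCC=C)ccc12 | intermediate
4 | 8-allyl-7-hydroxy-4H-chromen-4-one | O=c1ccoc2c(CC=C)c(O)ccc12 | intermediate (not isolated)
5 | 8-allyl-4-oxo-4H-chromen-7-yl acetate | CC(=O)Oc1ccc2c(c1CC=C)occc2=O | intermediate
6 | 4-hydroxyphenylboronic acid | OB(O)c1ccc(O)cc1 | starting material
7 | (S)-8-allyl-2-(4-hydroxyphenyl)-4-oxochroman-7-yl acetate | CC(=O)Oc1ccc2c(c1CC=C)O[C@H](c1ccc(O)cc1)CC2=O | intermediate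
8 | isoprene (2-methylbuta-1,3-diene) | C=CC(C)=C | starting material
9 | (S)-8-allyl-2-[4-hydroxy-3-(3-methylbut-2-en-1-yl)phenyl]-4-oxochroman-7-yl acetate | CC(=O)Oc1ccc2c(c1CC=C)O[C@H](c1ccc(O)c(CC=C(C)C)c1)CC2=O | intermediate (not isolated)
10 | (S)-8-allyl-2-(2,2-dimethylchroman-6-yl)-4-oxochroman-7-yl acetate | CC(=O)Oc1ccc2c(c1CC=C)O[C@H](c1ccc3c(c1)CCC(C)(C)O3)CC2=O | intermediate
11 | 2-methylbut-2-ene | CC=C(C)C | starting material
12 | (S)-2-(2,2-dimethylchroman-6-yl)-8-(3-methylbut-2-en-1-yl)-4-oxochroman-7-yl acetate | CC(=O)Oc1ccc2c(c1CC=C(C)C)O[C@H](c1ccc3c(c1)CCC(C)(C)O3)CC2=O | intermediate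
13 | euchrenone a17, (S)-2-(2,2-dimethylchroman-6-yl)-7-hydroxy-8-(3-methylbut-2-en-1-yl)chroman-4-one | CC(C)=CCc1c(O)ccc2c1O[C@H](c1ccc3c(c1)CCC(C)(C)O3)CC2=O | target

**Step count**

Total steps: 6. Longest linear sequence: 6 steps (1 to 13).

**Steps most likely to fail**

1. Step 4. The process at risk is loss of configuration at C-2, either by acid-induced heterolysis of the C-2–O-1 bond (a para-hydroxybenzylic ether) or by reversible opening of ring C to the chalcone. Cationic attack on the allyl alkene or a second alkylation of ring B could also compete. Fallback (sets out from compounds 8 and 5, returns at compound 10): the same annulation is run before the stereocentre exists. Commercial 4-bromophenol and isoprene 8 are combined under AgOTf catalysis in ClCH2CH2Cl to give 6-bromo-2,2-dimethylchroman F1. Bromine–lithium exchange (n-BuLi, THF, −78 °C), B(OiPr)3 and aqueous acid then give (2,2-dimethylchroman-6-yl)boronic acid F2. F2 is added to chromone 5 under the rhodium conditions of step 3 to give 10 directly, so that no acid meets the stereocentre; steps 5 and 6 follow unchanged.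

2. Step 3. The process at risk is protodeboronation of the electron-rich, unprotected boronic acid together with acyl transfer from the activated 7-acetate to the free phenol, so that turnover stalls. Fallback (sets out from compound 5, returns at compound 7): the phenol is carried through the addition as a silyl ether and unmasked separately. Chromone 5 is coupled with commercial 4-(tert-butyldimethylsilyloxy)phenylboronic acid under the same rhodium catalysis to give (S)-8-allyl-2-[4-(tert-butyldimethylsilyloxy)phenyl]-4-oxochroman-7-yl acetate F3. HF·pyridine in THF at 0 °C then frees the phenol without base to give 7.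

3. Step 2. The process at risk is regiochemical leakage of the [3,3] shift to C-6 and thermal degradation of the 2,3-unsubstituted pyranone at 200 °C. Fallback (sets out from compound 1, returns at compound 5): the allyl group is introduced by cross-coupling instead of rearrangement. Chromone 1 is iodinated at its most nucleophilic position C-8 (I2, HIO3, EtOH) to give 7-hydroxy-8-iodo-4H-chromen-4-one F4. Acetylation (Ac2O, pyridine) gives 8-iodo-4-oxo-4H-chromen-7-yl acetate F5. Stille coupling of F5 with allyltributylstannane (Pd(PPh3)4, toluene, 100 °C) gives 5.

**Further compounds**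

F1 | step 4 | 6-bromo-2,2-dimethylchroman | CC1(C)CCc2cc(Br)ccc2O1
F2 | step 4 | (2,2-dimethylchroman-6-yl)boronic acid | CC1(C)CCc2cc(B(O)O)ccc2O1
F3 | step 3 | (S)-8-allyl-2-[4-(tert-butyldimethylsilyloxy)phenyl]-4-oxochroman-7-yl acetate | CC(=O)Oc1ccc2c(c1CC=C)O[C@H](c1ccc(O[Si](C)(C)C(C)(C)C)cc1)CC2=O
F4 | step 2 | 7-hydroxy-8-iodo-4H-chromen-4-one | O=c1ccoc2c(I)c(O)ccc12
F5 | step 2 | 8-iodo-4-oxo-4H-chromen-7-yl acetate | CC(=O)Oc1ccc2c(c1I)occc2=O
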